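(The earlier runs and the new flask stem from a simulated flask from invented constants, noise included.)

1. Amounts first: the flask holds 0.300 M of Q against 1.5 M of L, and the amber run held 0.30 M against 2.1 M.

| flask | L | Q | remark | time |
|---|---|---|---|---|
| amber | 2.1 M | 0.30 M | run made earlier |  |
| flask | 1.5 M | 0.300 M |  | 12 d |

amber run (percent of the L charged)

| time / d | Z / % |
|---|---|
| 0.167 | 7.3 |
| 0.500 | 11.2 |
| 1.67 | 8.4 |
| 5.00 | 6.8 |
| 15.0 | 3.8 |

(standard deviation of a reading: 0.5 percentage points)

* the best time, 12 d at the latest, for Z
* the amount of Z, in percent of the L charged, at that time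



2. Define q, the Q share, as the charge of Q over the charge of L: 20.0% in the flask and 14.3% in the amber run, so the flask's share is larger. It is the part of the charged L that Q can take if each Q binds one L, which is an assumption of this reckoning.

3. The fraction of the charged L that Q does not take is then 1 − q, here 80.0%, whether it stands as L or as something L has become. This reckoning, which is separate from the forecast, expects that split in the flask at 12 d if Q is used up by then.

4. The amber readings of Z reach 11.2% at 0.500 d and fall to 3.8% at 15.0 d, so the search belongs early.

5. The hunch, taken as the forecast, gives 14.5% at 0.65 d, noting of the amber peak and Q: “which suggests Q limits Z, though one run cannot prove it”.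

6. The flask gives 12.5% at 0.629 d, so the forecast held within its margins.

    L ⇌ Z (K = 0.344, k = 0.0338 h⁻¹)
    Z ⇌ G (K = 0.160, k = 0.529 h⁻¹)
    G ⇌ D (K = 5.27, k = 0.0523 h⁻¹)
    Z ⇌ J (K = 2.70, k = 0.0277 h⁻¹)
    2 L → E (k = 0.00752 L mol⁻¹ h⁻¹)
    L + Q → X (k = 0.132 L mol⁻¹ h⁻¹)

The relaxation half-life of L and Z by their step alone, both ways together, is 0.219 d, short against 12 d, and in the flask Z over L stands at 0.351 at 6.00 d and 0.363 at 12.0 d, as L falls to 13.1%. In the flask at 12.0 d, Q, the limiting reagent of L + Q → X, stands at 0% of its own charge and X at 20.0% of the L charged against a q of 20.0%, while the neighbouring flask with 1.2 M of Q has a q of 80.0% and its X reaches 78.9% at 12.0 d.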